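**Retrosynthetic overview**

1. Target 15 ⇐ N-Boc amine 12 by Boc removal and reductive N-methylation; nothing else is touched once the stereocentre exists.
2. 12 ⇐ hispidulin 9 + enecarbamate 10 by a proposed catalytic enantioselective C8 aza-Friedel–Crafts reaction, which forms the aryl–pyrrolidine bond and the (R) centre in one step.
3. 9 ⇐ tribenzyl flavone 8 ⇐ chalcone 7 (ring C closed by oxidative cyclisation) ⇐ acetophenone 5 + aldehyde 6.
4. 5 ⇐ 2',4',6'-trihydroxyacetophenone 1 by dibenzylation, Elbs para-hydroxylation and O-methylation, which leaves only the future C8–H free.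
5. Ring order: rings A and B are bought, ring C is built in step 5, and the preformed pyrrolidine ring is attached in step 7.

Assumption: the target SMILES encodes (R) at pyrrolidine C2, and this benzylic amine centre is taken to be configurationally stable at or below room temperature outside strongly acidic or hot basic media.

**Route**

Step 1
Reactants: 1 2',4',6'-trihydroxyacetophenone
Product: 2 1-[2,4-bis(benzyloxy)-6-hydroxyphenyl]ethan-1-one
Conditions: BnBr (2.1 equiv), K2CO3 (2.2 equiv), DMF, 0 °C → rt, 16 h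
Reagents that add atoms: benzyl bromide, BrCc1ccccc1
Why: Williamson etherification in which the 4-OH and one ortho OH react while the remaining ortho OH, hydrogen-bonded to the ketone, stays free.

Step 2
Reactants: 2 1-[2,4-bis(benzyloxy)-6-hydroxyphenyl]ethan-1-one
Product: 4 1-[2,4-bis(benzyloxy)-3,6-dihydroxyphenyl]ethan-1-one, via potassium aryl sulfate 3 (not isolated)
Conditions: K2S2O8 (1.2 equiv), 10% aq. NaOH, pyridine, 0 °C → rt, 24 h; then conc. HCl to pH 1, toluene, 90 °C, 1 h
Reagents that add atoms: potassium peroxodisulfate, [K+].[K+].[O-]S(=O)(=O)OOS(=O)(=O)[O-]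
Why: Elbs persulfate oxidation, in which the phenoxide attacks peroxodisulfate through the carbon para to the free OH to give sulfate ester 3, whose acid hydrolysis unveils the hydroquinone without touching the benzyl ethers.

Step 3
Reactants: 4 1-[2,4-bis(benzyloxy)-3,6-dihydroxyphenyl]ethan-1-one
Product: 5 1-[2,4-bis(benzyloxy)-6-hydroxy-3-methoxyphenyl]ethan-1-one
Conditions: MeI (1.1 equiv), K2CO3 (1.1 equiv), acetone, Ar, rt → 40 °C
Reagents that add atoms: iodomethane, CI
Why: Williamson methylation selective for the new, non-chelated 3-OH because the 6-OH is tied up in a strong hydrogen bond to the acetyl carbonyl.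

Step 4
Reactants: 5 1-[2,4-bis(benzyloxy)-6-hydroxy-3-methoxyphenyl]ethan-1-one; 6 4-(benzyloxy)benzaldehyde
Product: 7 (2E)-1-[2,4-bis(benzyloxy)-6-hydroxy-3-methoxyphenyl]-3-[4-(benzyloxy)phenyl]prop-2-en-1-one
Conditions: KOH (50% aq.), EtOH, rt, 36 h; then dilute HCl
Reagents that add atoms: none
Why: Claisen–Schmidt (crossed aldol) condensation of the methyl ketone enolate with a non-enolisable aldehyde, dehydration giving the (E)-chalcone.

Step 5
Reactants: 7 (2E)-1-[2,4-bis(benzyloxy)-6-hydroxy-3-methoxyphenyl]-3-[4-(benzyloxy)phenyl]prop-2-en-1-one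
Product: 8 5,7-bis(benzyloxy)-2-[4-(benzyloxy)phenyl]-6-methoxy-4H-chromen-4-one
Conditions: I2 (10 mol%), DMSO, 120 °C, 2 h
Reagents that add atoms: none
Why: Iodine-catalysed oxidative cyclisation of a 2'-hydroxychalcone (oxa-Michael closure, α-iodination, loss of HI, DMSO as terminal oxidant) closes ring C through the only free phenol, which fixes OMe at C6 and H at C8.

Step 6
Reactants: 8 5,7-bis(benzyloxy)-2-[4-(benzyloxy)phenyl]-6-methoxy-4H-chromen-4-one
Product: 9 hispidulin, 5,7-dihydroxy-2-(4-hydroxyphenyl)-6-methoxy-4H-chromen-4-one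
Conditions: H2 (1 atm), 10% Pd/C, THF/MeOH (1:1), rt
Reagents that add atoms: none
Why: Catalytic hydrogenolysis of the three aryl benzyl ethers, under which the flavone enone and the aryl methyl ether are stable.

Step 7
Reactants: 9 hispidulin; 10 tert-butyl 2,3-dihydro-1H-pyrrole-1-carboxylate
Product: 12 tert-butyl (2R)-2-[5,7-dihydroxy-2-(4-hydroxyphenyl)-6-methoxy-4-oxo-4H-chromen-8-yl]pyrrolidine-1-carboxylate, via N-acyliminium phosphate ion pair 11 (not isolated)
Conditions: 3,3'-bis(2,4,6-triisopropylphenyl)-1,1'-binaphthyl-2,2'-diyl hydrogen phosphate (10 mol%, the enantiomer that delivers (2R)-12), 10 (1.5 equiv, syringe pump), 4 Å MS, MeCN (0.02 M), 0 °C → rt, 24–48 h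
Reagents that add atoms: none
Why: Proposed new method: the chiral phosphoric acid protonates enecarbamate 10 at C3 to give the cyclic N-acyliminium/chiral phosphate contact ion pair 11 while its phosphoryl oxygen hydrogen-bonds the acidic 7-OH of 9, so that C8 (the only unsubstituted ring A carbon, C6 being blocked by OMe) attacks one face of the iminium carbon in an ordered bifunctional transition state and rearomatisation gives the (R)-2-arylpyrrolidine; the closest known reaction types are the chiral-phosphoric-acid-catalysed aza-Friedel–Crafts addition of indoles to acyclic N–H enecarbamates and the racemic phenolic Mannich reaction of 5,7-dihydroxyflavones at C8; the facial sense is set by the catalyst enantiomer and must be confirmed by experiment.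

Step 8
Reactants: 12 tert-butyl (2R)-2-[5,7-dihydroxy-2-(4-hydroxyphenyl)-6-methoxy-4-oxo-4H-chromen-8-yl]pyrrolidine-1-carboxylate
Product: 13 5,7-dihydroxy-2-(4-hydroxyphenyl)-6-methoxy-8-[(2R)-pyrrolidin-2-yl]-4H-chromen-4-one hydrochloride
Conditions: HCl (4 M in 1,4-dioxane, 10 equiv), 0 °C, 2 h; evaporate below 20 °C
Reagents that add atoms: hydrogen chloride, Cl
Why: Acidolysis of the tert-butyl carbamate (loss of tert-butyl cation, then decarboxylation) at 0 °C breaks no bond to the stereocentre, and isolating the amine as its ammonium chloride prevents phenoxide-assisted retro-Mannich racemisation.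

Step 9
Reactants: 13 5,7-dihydroxy-2-(4-hydroxyphenyl)-6-methoxy-8-[(2R)-pyrrolidin-2-yl]-4H-chromen-4-one hydrochloride
Product: 15 5,7-dihydroxy-2-(4-hydroxyphenyl)-6-methoxy-8-[(2R)-1-methylpyrrolidin-2-yl]-4H-chromen-4-one, via N-methylideneiminium chloride 14 (not isolated)
Conditions: 37% aq. HCHO (3 equiv), 2-picoline–borane (1.2 equiv), NaOAc (1.0 equiv), MeOH/AcOH (10:1), 0 °C → rt, 3 h
Reagents that add atoms: formaldehyde, C=O
Why: Reductive amination (Borch-type N-methylation) in which the secondary amine condenses with formaldehyde to iminium 14, which the amine–borane reduces at about pH 5 without touching the flavone carbonyl or the stereocentre.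

**Compound list**

1 | 2',4',6'-trihydroxyacetophenone, 1-(2,4,6-trihydroxyphenyl)ethan-1-one | CC(=O)c1c(O)cc(O)cc1O | starting material
2 | 1-[2,4-bis(benzyloxy)-6-hydroxyphenyl]ethan-1-one | CC(=O)c1c(O)cc(OCc2ccccc2)cc1OCc1ccccc1 | intermediate
3 | potassium 3-acetyl-2,6-bis(benzyloxy)-4-hydroxyphenyl sulfate | CC(=O)c1c(O)cc(OCc2ccccc2)c(OS(=O)(=O)[O-])c1OCc1ccccc1.[K+] | intermediate (not isolated)
4 | 1-[2,4-bis(benzyloxy)-3,6-dihydroxyphenyl]ethan-1-one | CC(=O)c1c(O)cc(OCc2ccccc2)c(O)c1OCc1ccccc1 | intermediate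
5 | 1-[2,4-bis(benzyloxy)-6-hydroxy-3-methoxyphenyl]ethan-1-one | CC(=O)c1c(O)cc(OCc2ccccc2)c(OC)c1OCc1ccccc1 | intermediate
6 | 4-(benzyloxy)benzaldehyde | O=Cc1ccc(OCc2ccccc2)cc1 | starting material
7 | (2E)-1-[2,4-bis(benzyloxy)-6-hydroxy-3-methoxyphenyl]-3-[4-(benzyloxy)phenyl]prop-2-en-1-one | O=C(/C=C/c1ccc(OCc2ccccc2)cc1)c1c(O)cc(OCc2ccccc2)c(OC)c1OCc1ccccc1 | intermediate
8 | 5,7-bis(benzyloxy)-2-[4-(benzyloxy)phenyl]-6-methoxy-4H-chromen-4-one | COc1c(OCc2ccccc2)cc2oc(-c3ccc(OCc4ccccc4)cc3)cc(=O)c2c1OCc1ccccc1 | intermediate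
9 | hispidulin, 5,7-dihydroxy-2-(4-hydroxyphenyl)-6-methoxy-4H-chromen-4-one | COc1c(O)cc2oc(-c3ccc(O)cc3)cc(=O)c2c1O | intermediate
10 | tert-butyl 2,3-dihydro-1H-pyrrole-1-carboxylate | CC(C)(C)OC(=O)N1CCC=C1 | starting material
11 | 1-(tert-butoxycarbonyl)-3,4-dihydro-2H-pyrrol-1-ium 3,3'-bis(2,4,6-triisopropylphenyl)-1,1'-binaphthyl-2,2'-diyl phosphate, ion pair (axial stereochemistry of the anion not shown) | CC(C)(C)OC(=O)[N+]1=CCCC1.[O-]P1(=O)Oc2c(-c3c(C(C)C)cc(C(C)C)cc3C(C)C)cc3ccccc3c2-c2c(O1)c(-c3c(C(C)C)cc(C(C)C)cc3C(C)C)cc3ccccc23 | intermediate (not isolated)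
12 | tert-butyl (2R)-2-[5,7-dihydroxy-2-(4-hydroxyphenyl)-6-methoxy-4-oxo-4H-chromen-8-yl]pyrrolidine-1-carboxylate | COc1c(O)c([C@H]2CCCN2C(=O)OC(C)(C)C)c2oc(-c3ccc(O)cc3)cc(=O)c2c1O | intermediate
13 | 5,7-dihydroxy-2-(4-hydroxyphenyl)-6-methoxy-8-[(2R)-pyrrolidin-2-yl]-4H-chromen-4-one hydrochloride | COc1c(O)c([C@H]2CCCN2)c2oc(-c3ccc(O)cc3)cc(=O)c2c1O.Cl | intermediate
14 | (2R)-2-[5,7-dihydroxy-2-(4-hydroxyphenyl)-6-methoxy-4-oxo-4H-chromen-8-yl]-1-methylidenepyrrolidin-1-ium chloride | COc1c(O)c([C@H]2CCC[N+]2=C)c2oc(-c3ccc(O)cc3)cc(=O)c2c1O.[Cl-] | intermediate (not isolated)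
15 | 5,7-dihydroxy-2-(4-hydroxyphenyl)-6-methoxy-8-[(2R)-1-methylpyrrolidin-2-yl]-4H-chromen-4-one | COc1c(O)c([C@H]2CCCN2C)c2oc(-c3ccc(O)cc3)cc(=O)c2c1O | target

**Step count and risks**

Total step count: 9. Longest linear sequence: 9 steps (1 → 15); compounds 6 and 10 are bought.

The three steps most likely to fail:

Step 7 (the proposed new method). The likely failure modes are low conversion (9 is sparingly soluble and only moderately nucleophilic) or low enantiomeric excess. Enantiomeric excess is read by chiral HPLC, and the absolute configuration is checked by X-ray analysis of hydrochloride 13. The fallback uses known chemistry and sets out from 9. A Lewis-acid-catalysed N-acyliminium amidoalkylation with tert-butyl 2-methoxypyrrolidine-1-carboxylate (COC1CCCN1C(=O)OC(C)(C)C) and Sc(OTf)3 (10 mol%) in MeCN at rt gives racemic tert-butyl 2-[5,7-dihydroxy-2-(4-hydroxyphenyl)-6-methoxy-4-oxo-4H-chromen-8-yl]pyrrolidine-1-carboxylate F1. Preparative supercritical-fluid chromatography on an amylose tris(3,5-dimethylphenylcarbamate) phase then separates 12 from tert-butyl (2S)-2-[5,7-dihydroxy-2-(4-hydroxyphenyl)-6-methoxy-4-oxo-4H-chromen-8-yl]pyrrolidine-1-carboxylate F2. The fallback comes back to the route at 12.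

Step 2 (Elbs oxidation). Yields of this reaction are typically modest, with much recovered phenol and some tar. The fallback sets out from 2 and replaces the persulfate route by a quinone route. Teuber oxidation with ON(SO3K)2 (2.5 equiv, KH2PO4-buffered acetone/water, rt) gives 2-acetyl-3,5-bis(benzyloxy)cyclohexa-2,5-diene-1,4-dione F3. Na2S2O4 (EtOAc/water, rt) reduces it to the hydroquinone, and the fallback comes back to the route at 4.

Step 8 (Boc removal). While the carbamate is protonated, reversible ionisation of the electron-rich benzylic C–N bond could erode the enantiomeric excess, and the tert-butyl cation could alkylate ring B. The fallback sets out from 12 and exchanges the carbamate under base-buffered, non-protic conditions with all phenols masked. TBSOTf (6 equiv) and 2,6-lutidine (8 equiv) in CH2Cl2 at 0 °C give tert-butyldimethylsilyl (2R)-2-{5,7-bis[(tert-butyldimethylsilyl)oxy]-2-{4-[(tert-butyldimethylsilyl)oxy]phenyl}-6-methoxy-4-oxo-4H-chromen-8-yl}pyrrolidine-1-carboxylate F4. Methanolic HCl (1.25 M, 0 °C → rt) then cleaves the silyl carbamate and the silyl ethers with decarboxylation, and the fallback comes back to the route at 13.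

**Further compounds**

F1 | step 7 | racemic tert-butyl 2-[5,7-dihydroxy-2-(4-hydroxyphenyl)-6-methoxy-4-oxo-4H-chromen-8-yl]pyrrolidine-1-carboxylate | COc1c(O)c(C2CCCN2C(=O)OC(C)(C)C)c2oc(-c3ccc(O)cc3)cc(=O)c2c1O
F2 | step 7 | tert-butyl (2S)-2-[5,7-dihydroxy-2-(4-hydroxyphenyl)-6-methoxy-4-oxo-4H-chromen-8-yl]pyrrolidine-1-carboxylate | COc1c(O)c([C@@H]2CCCN2C(=O)OC(C)(C)C)c2oc(-c3ccc(O)cc3)cc(=O)c2c1O
F3 | step 2 | 2-acetyl-3,5-bis(benzyloxy)cyclohexa-2,5-diene-1,4-dione | CC(=O)C1=C(OCc2ccccc2)C(=O)C(OCc2ccccc2)=CC1=O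
F4 | step 8 | tert-butyldimethylsilyl (2R)-2-{5,7-bis[(tert-butyldimethylsilyl)oxy]-2-{4-[(tert-butyldimethylsilyl)oxy]phenyl}-6-methoxy-4-oxo-4H-chromen-8-yl}pyrrolidine-1-carboxylate | COc1c(O[Si](C)(C)C(C)(C)C)c([C@H]2CCCN2C(=O)O[Si](C)(C)C(C)(C)C)c2oc(-c3ccc(O[Si](C)(C)C(C)(C)C)cc3)cc(=O)c2c1O[Si](C)(C)C(C)(C)C
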